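(All constants stand for no real mixture; the run is a simulation.)

The trap in these flasks is to read the equivalents of second substrate as its grip on the catalyst, for that grip is binding constant times concentration, and the binding constant of starting material stands 10.9 times higher.

    2 free catalyst ⇌ resting dimer, settled at all times (K1 = 220 M⁻¹)
    partner + catalyst intermediate A → free catalyst + target (k2 = 2.59 M⁻¹ min⁻¹)
    partner + catalyst intermediate B → free catalyst + second product (k3 = 3.32 M⁻¹ min⁻¹)
    second substrate + free catalyst ⇌ catalyst intermediate B (K4 = 11 M⁻¹, k4 = 5.57 M⁻¹ min⁻¹)
    starting material + free catalyst ⇌ catalyst intermediate A (K5 = 120 M⁻¹, k5 = 419 M⁻¹ min⁻¹)
    partner + target → over-reaction product (k6 = 0.0151 M⁻¹ min⁻¹)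

| flask | starting material | second substrate | partner | free catalyst | time | remark |
|---|---|---|---|---|---|---|
| spring | 33 mM | 0.500 equiv | 1.20 equiv (in portions, 3) | 12 mol% | 3.0 h | the portions of partner follow each other after 1.0 h, the first at the start |
| winter | 33 mM | 1.00 equiv | 1.20 equiv (in portions, 3) | 12 mol% | 3.0 h | the portions of partner follow each other after 1.0 h, the first at the start |
| summer | 33 mM | 2.00 equiv | 1.20 equiv (in portions, 3) | 12 mol% | 3.0 h | the portions of partner follow each other after 1.0 h, the first at the start |

* amount of target at the end, in percent of the starting material charged for spring, winter, summer, in this order
* the shape of the row from first to last (falls all the way / rises all the way / falls, then rises / hardly changes / rises, then falls)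

- where a step has two of a species, its rate is k times that concentration squared, and two are used at each turn
- "hardly changes" means that all values lie within two and a half points (for a concentration: within two and a half percent of the largest)
- run time (spring): 3.0 h

- On the fastest rung, in spring, starting material binds with a forward half-life of 0.42 min, and catalyst intermediate A releases it at 3.49 min⁻¹, which is faster than the first portion of partner captures that intermediate, at 0.0342 min⁻¹.
- Catalyst intermediate B likewise releases second substrate at 0.506 min⁻¹, faster than that portion captures it, at 0.0438 min⁻¹, so in spring, with that portion in the flask, both intermediates stay close to balance with free catalyst, a pre-equilibrium, and control passes from binding to capture by partner.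
- On the next rung, catalyst intermediate A in spring has a half-life of 0.11 h by capture with partner alone, with the whole partner charge counted at once, which is longer than the binding half-life but shorter than the run.
- On the slowest rung, the spring half-life of target by over-reaction, 19 h, is long against the run of 3.0 h, so by my reckoning over-reaction is a small correction to target.
- Balance cancels free catalyst from the ratio of the two intermediates: the hold ratio ρ, defined as [catalyst intermediate B]/[catalyst intermediate A], equals H times [second substrate]/[starting material], where H, the binding constant of second substrate over that of starting material, is 0.0917.
- At the start, ρ is 0.0458 in spring, 0.0917 in winter and 0.183 in summer.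
- Target forms at a rate proportional to catalyst intermediate A at a given concentration of partner, and of the catalyst held in the two intermediates, with free catalyst and resting dimer left uncounted, the share of A is one part in one plus ρ.
- Taking target to follow that share at its start value, a rough estimate that leaves out those two forms and the course of partner, my reckoning puts target in winter at 0.958 of spring and in summer at 0.884 of spring, a row that falls all the way; it gives these ratios and no absolute level.
- The forecast reads 54.5 %, 52 % and 48 %, shape falls all the way, in its words: “More second substrate diverts catalyst and burns partner through intermediate B”.
- The flasks give 55.3 %, 53.3 % and 49.8 % of target, a row that falls all the way, so summer stands at 0.901 of spring against the reckoned 0.884, with starting material left at 37.7 % in spring and 43.6 % in summer. In spring after 2.00 h, H and the substrates left give ρ as 0.0736, while the catalyst forms read 0.0677. In summer after 3.00 h, H and the substrates left give ρ as 0.383, while the catalyst forms read 0.347.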